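Ring E (cyclohexene; C1 methyl-bearing, C3 bearing ring A, C4 the aroyl group of ring C, C5 ring D) is disconnected at C2–C3 and C4–C5. Both bonds form in one silicon-tethered intramolecular Diels–Alder reaction: a (Z)-dienylsilane (C5–C6–C1–C2), bound through silicon to the ortho-oxygen of ring A next to C3, adds to a (Z)-enone (C3=C4) on the same ring. This ortho-hydroxyl is the exploited feature: the tether fixes regiochemistry and forces ring A exo through a cis-fused oxasiline, and the silicon left on C2 is then removed by protodesilylation with allyl shift, which places the alkene at C1=C2. The racemate is resolved before deprotection.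

Key step: step 18

Remark: ring A = 2,6-dioxygenated phenyl carrying the cinnamoyl group, ring B = aryl of that cinnamoyl group, ring C = aryl of the C4 ketone, ring D = aryl on C5, ring E = cyclohexene (C2 = vinylic CH, C6 = CH2); TBS = tert-butyldimethylsilyl.
Remark: boronate 16 and the other starting materials are taken to be commercially available; 24 and 26 are racemates drawn as the enantiomer that is carried on; the carbinol centre of 19, 21 and 22 is racemic and is destroyed in step 17.

Step 1
Reactants: 1 2,4-dihydroxybenzaldehyde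
Product: 2 2,4-diacetoxybenzaldehyde
Conditions: Ac2O, pyridine, DMAP (cat.), CH2Cl2, 0 °C to rt
Reagents that add atoms: acetic anhydride CC(=O)OC(C)=O
Why: Acylation of both phenols (nucleophilic acyl substitution) gives base-labile esters for ring B that survive BF3 and keep the ortho-oxygen from closing a flavylium ring in step 3.

Step 2
Reactants: 3 1-(2,4-dihydroxyphenyl)ethanone
Product: 4 1-(2,4-dihydroxy-3-iodophenyl)ethanone
Conditions: I2, HIO3, EtOH/H2O, 40 °C
Reagents that add atoms: iodine [I][I]; iodic acid OI(=O)=O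
Why: Electrophilic aromatic iodination of the resorcinol core should go to the doubly activated position between the two hydroxyls, the usual outcome for this ketone under oxidative iodination.

Step 3
Reactants: 4 1-(2,4-dihydroxy-3-iodophenyl)ethanone; 2 2,4-diacetoxybenzaldehyde
Product: 5 (E)-3-(2,4-diacetoxyphenyl)-1-(2,4-dihydroxy-3-iodophenyl)prop-2-en-1-one
Conditions: BF3·OEt2, 1,4-dioxane, rt
Reagents that add atoms: none
Why: Lewis-acid-mediated Claisen–Schmidt condensation (aldol addition and dehydration through the BF2 chelate of the ortho-hydroxy ketone) should give the (E)-enone while sparing the aryl acetates.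

Step 4
Reactants: 1 2,4-dihydroxybenzaldehyde
Product: 6 2,4-bis(tert-butyldimethylsilyloxy)benzaldehyde
Conditions: TBSCl, imidazole, DMF, rt
Reagents that add atoms: tert-butyl(chloro)dimethylsilane CC(C)(C)[Si](C)(C)Cl
Why: Silylation of both phenols gives ethers for ring D that tolerate the phosphonate anion of step 8 and the tert-butyllithium of step 9.

Step 5
Reactants: 7 prop-2-yn-1-ol
Product: 9 (Z)-3-iodo-2-methylprop-2-en-1-ol, via alkenylmagnesium chelate 8 (not isolated)
Conditions: MeMgBr (3 equiv), CuI (10 mol%), THF, −10 °C to rt; I2, −78 to 0 °C; aq. NH4Cl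
Reagents that add atoms: methylmagnesium bromide C[Mg]Br; iodine [I][I]
Why: Copper-catalysed anti-carbomagnesiation of the propargylic alkoxide puts magnesium cis to the CH2O arm in a five-membered chelate and iodinolysis with retention gives the (Z)-iodide, the geometry that later places silicon on the inside position of the diene.

Step 6
Reactants: 9 (Z)-3-iodo-2-methylprop-2-en-1-ol
Product: 10 (Z)-3-bromo-1-iodo-2-methylprop-1-ene
Conditions: CBr4, PPh3, CH2Cl2, 0 °C
Reagents that add atoms: tetrabromomethane BrC(Br)(Br)Br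
Why: Appel bromination (SN2 on the alkoxyphosphonium ion) converts the primary allylic alcohol into the bromide without touching the vinyl iodide.

Step 7
Reactants: 10 (Z)-3-bromo-1-iodo-2-methylprop-1-ene
Product: 11 diethyl [(Z)-3-iodo-2-methylprop-2-en-1-yl]phosphonate
Conditions: P(OEt)3, neat, 100 °C
Reagents that add atoms: triethyl phosphite CCOP(OCC)OCC
Why: Michaelis–Arbuzov reaction at the primary allylic bromide gives the phosphonate, the vinyl iodide being inert to the phosphite.

Step 8
Reactants: 11 diethyl [(Z)-3-iodo-2-methylprop-2-en-1-yl]phosphonate; 6 2,4-bis(tert-butyldimethylsilyloxy)benzaldehyde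
Product: 12 (1E,3Z)-1-[2,4-bis(tert-butyldimethylsilyloxy)phenyl]-4-iodo-3-methylbuta-1,3-diene
Conditions: NaN(SiMe3)2, THF, −78 °C; then 6, −78 to 0 °C
Reagents that add atoms: none
Why: Horner–Wadsworth–Emmons olefination through the α-carbon of the allylic phosphonate anion should form the styrenyl double bond with E geometry, the iodo-substituted double bond keeping its Z geometry at low temperature.

Step 9
Reactants: 12 (1E,3Z)-1-[2,4-bis(tert-butyldimethylsilyloxy)phenyl]-4-iodo-3-methylbuta-1,3-diene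
Product: 14 chloro(diethyl){(1Z,3E)-4-[2,4-bis(tert-butyldimethylsilyloxy)phenyl]-2-methylbuta-1,3-dien-1-yl}silane, via dienyllithium 13 (not isolated)
Conditions: t-BuLi (2.1 equiv), Et2O, −78 °C; cannulated into Et2SiCl2 (5 equiv), −78 °C to rt; volatiles removed in vacuo, used crude
Reagents that add atoms: dichlorodiethylsilane CC[Si](Cl)(Cl)CC
Why: Iodine–lithium exchange and silylation of the alkenyllithium both proceed with retention of the double-bond geometry, and the excess of dichlorosilane limits the reaction to monosubstitution.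

Step 10
Reactants: 1 2,4-dihydroxybenzaldehyde
Product: 15 2,4-dihydroxy-3-iodobenzaldehyde
Conditions: I2, HIO3, EtOH/H2O, 40 °C
Reagents that add atoms: iodine [I][I]; iodic acid OI(=O)=O
Why: Electrophilic aromatic iodination between the two hydroxyls, as in step 2, provides the handle for the side chain of ring C.

Step 11
Reactants: 15 2,4-dihydroxy-3-iodobenzaldehyde; 16 (E)-4,4,5,5-tetramethyl-2-(3-methylbut-1-en-1-yl)-1,3,2-dioxaborolane
Product: 17 2,4-dihydroxy-3-[(E)-3-methylbut-1-en-1-yl]benzaldehyde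
Conditions: Pd(dppf)Cl2 (5 mol%), K2CO3, 1,4-dioxane/H2O, 80 °C
Reagents that add atoms: none
Why: Suzuki–Miyaura cross-coupling transfers the alkenyl group with retention of its E geometry and tolerates the free phenols and the aldehyde.

Step 12
Reactants: 17 2,4-dihydroxy-3-[(E)-3-methylbut-1-en-1-yl]benzaldehyde
Product: 18 2,4-bis(tert-butyldimethylsilyloxy)-3-[(E)-3-methylbut-1-en-1-yl]benzaldehyde
Conditions: TBSOTf, 2,6-lutidine, CH2Cl2, 0 °C to rt
Reagents that add atoms: tert-butyldimethylsilyl trifluoromethanesulfonate CC(C)(C)[Si](C)(C)OS(=O)(=O)C(F)(F)F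
Why: Silylation with the silyl triflate caps both phenols, including the hindered hydrogen-bonded one, so that the later alkynol, allylic alcohol and enone cannot cyclise onto the ortho-oxygen of ring C.

Step 13
Reactants: 18 2,4-bis(tert-butyldimethylsilyloxy)-3-[(E)-3-methylbut-1-en-1-yl]benzaldehyde
Product: 19 1-{2,4-bis(tert-butyldimethylsilyloxy)-3-[(E)-3-methylbut-1-en-1-yl]phenyl}prop-2-yn-1-ol (racemic)
Conditions: HC≡CMgBr, THF, −78 to 0 °C; aq. NH4Cl at −20 °C
Reagents that add atoms: ethynylmagnesium bromide C#C[Mg]Br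
Why: 1,2-Addition of the alkynyl Grignard reagent to the aldehyde gives the propargylic alcohol, whose new stereocentre is left racemic because it is oxidised away in step 17.

Step 14
Reactants: 5 (E)-3-(2,4-diacetoxyphenyl)-1-(2,4-dihydroxy-3-iodophenyl)prop-2-en-1-one; 14 chloro(diethyl)dienylsilane
Product: 20 tethered aryl iodide (5 silylated by 14 at the ring A oxygen para to the acyl group)
Conditions: imidazole, CH2Cl2, 0 °C
Reagents that add atoms: none
Why: Silyl ether formation occurs at the free hydroxyl para to the acyl group of ring A, the other hydroxyl being held in a hydrogen bond to the ketone, which installs the tether on the oxygen next to the future C3.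

Step 15
Reactants: 20 tethered aryl iodide; 19 propargylic alcohol
Product: 21 tethered alkynol (iodine of 20 replaced by the 3-hydroxy-3-arylprop-1-yn-1-yl group of 19)
Conditions: Pd(PPh3)2Cl2 (5 mol%), CuI (5 mol%), Et3N, THF, rt
Reagents that add atoms: none
Why: Sonogashira coupling of the terminal alkyne with the aryl iodide joins the two carbons that become C3 and C4 to ring A under mild conditions that the acetates, the silyl ethers and the diene tolerate.

Step 16
Reactants: 21 tethered alkynol
Product: 22 tethered (Z)-allylic alcohol (ring A and the carbinol carbon cis on the new alkene)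
Conditions: H2 (1 atm), Pd/CaCO3 poisoned with Pb(OAc)2 (Lindlar catalyst), quinoline, EtOAc, 0 °C
Reagents that add atoms: none
Why: Syn semihydrogenation of the alkyne on the poisoned palladium surface gives the (Z)-alkene, the hindered silyl diene and the chalcone double bond being hydrogenated much more slowly.

Step 17
Reactants: 22 tethered (Z)-allylic alcohol
Product: 23 tethered (Z)-enone
Conditions: activated MnO2, CH2Cl2, 0 °C, dark
Reagents that add atoms: none
Why: MnO2 oxidation of the doubly activated (benzylic and allylic) alcohol gives the (Z)-enone under neutral conditions that should not isomerise the double bond.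

Step 18
Reactants: 23 tethered (Z)-enone
Product: 24 racemic cis-fused cycloadduct (2R,3S,4R,5S drawn)
Conditions: toluene (0.005 M), BHT, base-washed glassware, 90 °C, dark
Reagents that add atoms: none
Why: Thermal type 1 intramolecular Diels–Alder reaction through a temporary silicon tether: a concerted suprafacial [4π+2π] addition of the (Z)-dienylsilane (C5=C6–C1=C2) to the (Z)-enone (C3=C4), the closest known reaction types being silicon-tethered intramolecular Diels–Alder reactions of dienylsilyl ethers and the cis-fused-only cycloadditions of tethered (Z)-dienes. It closes ring E by cycloaddition (C2–C3 and C4–C5 formed together) and, with the same C2–C3 bond, the six-membered 1,2-oxasiline ring (Si–O–ring A–C3–C2), which can only be cis-fused because silicon sits on the inside position of the diene terminus. This geometric constraint forces ring A exo, which sets C3 trans to ring D on C5 (the outside substituent of the E styrenyl terminus) and C2 with silicon cis to ring A, while the Z geometry of the dienophile is transferred stereospecifically, so the aroyl group on C4 is cis to ring A and trans to ring D. Regiochemistry (C2 to C3, C5 to C4) is fixed by the tether and agrees with the polarisation of the aryl diene and the enone. The step needs the enone to stay Z and the chalcone enone to stay out of the reaction: moderate temperature, exclusion of light, acid and nucleophiles, high dilution and the para position of the cinnamoyl group relative to the tether oxygen should secure this. The substrate is achiral, so 24 forms as a racemate.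

Step 19
Reactants: 24 racemic cycloadduct
Product: 26 racemic protected cyclohexene (3S,4R,5S drawn), via silyl trifluoroacetate 25 (not isolated)
Conditions: CF3CO2H (3 equiv), CH2Cl2, −20 to 0 °C; then aq. NaHCO3, THF
Reagents that add atoms: none
Why: Electrophilic substitution of the allylsilane with allyl shift (SE2′) adds the proton to C6 and expels silicon from C2 through the β-silyl cation at C1, so that the alkene ends at C1=C2, C2 ceases to be a stereocentre and hydrolysis of the silyl ester frees the ring A hydroxyl, with C3, C4 and C5 untouched.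

Step 20
Reactants: 26 racemic protected cyclohexene
Product: 27 (3S,4R,5S)-protected cyclohexene (single enantiomer)
Conditions: preparative SFC on an amylose tris(3,5-dimethylphenylcarbamate) phase, CO2/i-PrOH, 35 °C
Reagents that add atoms: none
Why: Resolution by chromatography on a chiral stationary phase separates the enantiomers of the racemate formed in step 18 and so fixes the absolute configuration, no stereocentre being epimerisable under these neutral conditions.

Step 21
Reactants: 27 (3S,4R,5S)-protected cyclohexene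
Product: 28 Artonin C
Conditions: K2CO3, MeOH/THF, argon, 0 °C to rt; aq. NH4Cl
Reagents that add atoms: none
Why: Base-mediated methanolysis cleaves the two aryl acetates and the four aryl silyl ethers, and the phenoxide that appears ortho to the C4 ketone suppresses enolisation, so that the only epimerisable centre C4 should keep its configuration.

Compound list
1 | 2,4-dihydroxybenzaldehyde | O=Cc1ccc(O)cc1O | starting material
2 | 2,4-diacetoxybenzaldehyde | CC(=O)Oc1ccc(C=O)c(OC(C)=O)c1 | intermediate
3 | 1-(2,4-dihydroxyphenyl)ethanone | CC(=O)c1ccc(O)cc1O | starting material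
4 | 1-(2,4-dihydroxy-3-iodophenyl)ethanone | CC(=O)c1ccc(O)c(I)c1O | intermediate
5 | (E)-3-(2,4-diacetoxyphenyl)-1-(2,4-dihydroxy-3-iodophenyl)prop-2-en-1-one | CC(=O)Oc1ccc(/C=C/C(=O)c2ccc(O)c(I)c2O)c(OC(C)=O)c1 | intermediate
6 | 2,4-bis(tert-butyldimethylsilyloxy)benzaldehyde | O=Cc1ccc(O[Si](C)(C)C(C)(C)C)cc1O[Si](C)(C)C(C)(C)C | intermediate
7 | prop-2-yn-1-ol | C#CCO | starting material
8 | alkenylmagnesium chelate: bromomagnesium (Z)-3-(bromomagnesio)-2-methylprop-2-en-1-olate (not isolated) | Br[Mg]OC/C(C)=C\[Mg]Br | intermediate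
9 | (Z)-3-iodo-2-methylprop-2-en-1-ol | OC/C(C)=C\I | intermediate
10 | (Z)-3-bromo-1-iodo-2-methylprop-1-ene | BrC/C(C)=C\I | intermediate
11 | diethyl [(Z)-3-iodo-2-methylprop-2-en-1-yl]phosphonate | CCOP(=O)(OCC)C/C(C)=C\I | intermediate
12 | (1E,3Z)-1-[2,4-bis(tert-butyldimethylsilyloxy)phenyl]-4-iodo-3-methylbuta-1,3-diene | I/C=C(C)\C=C\c1ccc(O[Si](C)(C)C(C)(C)C)cc1O[Si](C)(C)C(C)(C)C | intermediate
13 | dienyllithium: (1Z,3E)-4-[2,4-bis(tert-butyldimethylsilyloxy)phenyl]-2-methylbuta-1,3-dien-1-yllithium (not isolated) | [Li]/C=C(C)\C=C\c1ccc(O[Si](C)(C)C(C)(C)C)cc1O[Si](C)(C)C(C)(C)C | intermediate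
14 | chloro(diethyl){(1Z,3E)-4-[2,4-bis(tert-butyldimethylsilyloxy)phenyl]-2-methylbuta-1,3-dien-1-yl}silane | CC[Si](Cl)(CC)/C=C(C)\C=C\c1ccc(O[Si](C)(C)C(C)(C)C)cc1O[Si](C)(C)C(C)(C)C | intermediate
15 | 2,4-dihydroxy-3-iodobenzaldehyde | O=Cc1ccc(O)c(I)c1O | intermediate
16 | (E)-4,4,5,5-tetramethyl-2-(3-methylbut-1-en-1-yl)-1,3,2-dioxaborolane | CC(C)/C=C/B1OC(C)(C)C(C)(C)O1 | starting material
17 | 2,4-dihydroxy-3-[(E)-3-methylbut-1-en-1-yl]benzaldehyde | CC(C)/C=C/c1c(O)ccc(C=O)c1O | intermediate
18 | 2,4-bis(tert-butyldimethylsilyloxy)-3-[(E)-3-methylbut-1-en-1-yl]benzaldehyde | CC(C)/C=C/c1c(O[Si](C)(C)C(C)(C)C)ccc(C=O)c1O[Si](C)(C)C(C)(C)C | intermediate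
19 | 1-{2,4-bis(tert-butyldimethylsilyloxy)-3-[(E)-3-methylbut-1-en-1-yl]phenyl}prop-2-yn-1-ol (racemic) | C#CC(O)c1ccc(O[Si](C)(C)C(C)(C)C)c(/C=C/C(C)C)c1O[Si](C)(C)C(C)(C)C | intermediate
20 | tethered aryl iodide: (E)-3-(2,4-diacetoxyphenyl)-1-[4-({diethyl[(1Z,3E)-4-(2,4-bis(TBS-oxy)phenyl)-2-methylbuta-1,3-dien-1-yl]silyl}oxy)-2-hydroxy-3-iodophenyl]prop-2-en-1-one | CC(=O)Oc1ccc(/C=C/C(=O)c2ccc(O[Si](CC)(CC)/C=C(C)\C=C\c3ccc(O[Si](C)(C)C(C)(C)C)cc3O[Si](C)(C)C(C)(C)C)c(I)c2O)c(OC(C)=O)c1 | intermediate
21 | tethered alkynol: 20 with iodine replaced by the 3-hydroxy-3-{2,4-bis(TBS-oxy)-3-[(E)-3-methylbut-1-en-1-yl]phenyl}prop-1-yn-1-yl group (carbinol racemic) | CC(=O)Oc1ccc(/C=C/C(=O)c2ccc(O[Si](CC)(CC)/C=C(C)\C=C\c3ccc(O[Si](C)(C)C(C)(C)C)cc3O[Si](C)(C)C(C)(C)C)c(C#CC(O)c3ccc(O[Si](C)(C)C(C)(C)C)c(/C=C/C(C)C)c3O[Si](C)(C)C(C)(C)C)c2O)c(OC(C)=O)c1 | intermediate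
22 | tethered (Z)-allylic alcohol: alkyne of 21 reduced to the (Z)-alkene (carbinol racemic) | CC(=O)Oc1ccc(/C=C/C(=O)c2ccc(O[Si](CC)(CC)/C=C(C)\C=C\c3ccc(O[Si](C)(C)C(C)(C)C)cc3O[Si](C)(C)C(C)(C)C)c(/C=C\C(O)c3ccc(O[Si](C)(C)C(C)(C)C)c(/C=C/C(C)C)c3O[Si](C)(C)C(C)(C)C)c2O)c(OC(C)=O)c1 | intermediate
23 | tethered (Z)-enone: carbinol of 22 oxidised to the ketone; ring A and the aroyl group cis on the enone; (1Z,3E)-dienylsilyl ether on the adjacent ring A oxygen | CC(=O)Oc1ccc(/C=C/C(=O)c2ccc(O[Si](CC)(CC)/C=C(C)\C=C\c3ccc(O[Si](C)(C)C(C)(C)C)cc3O[Si](C)(C)C(C)(C)C)c(/C=C\C(=O)c3ccc(O[Si](C)(C)C(C)(C)C)c(/C=C/C(C)C)c3O[Si](C)(C)C(C)(C)C)c2O)c(OC(C)=O)c1 | intermediate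
24 | racemic cycloadduct (2R,3S,4R,5S drawn): ring E with C6=C1 alkene, cis-fused to a benzo-1,2-oxasiline through C2 (Si) and C3 (ring A); silicon, ring A and the aroyl group mutually cis, ring D trans | CC1=C[C@H](c2ccc(O[Si](C)(C)C(C)(C)C)cc2O[Si](C)(C)C(C)(C)C)[C@@H](C(=O)c2ccc(O[Si](C)(C)C(C)(C)C)c(/C=C/C(C)C)c2O[Si](C)(C)C(C)(C)C)[C@@H]2[C@H]1[Si](CC)(CC)Oc1ccc(C(=O)/C=C/c3ccc(OC(C)=O)cc3OC(C)=O)c(O)c12 | intermediate
25 | silyl trifluoroacetate: 26 carrying an O–SiEt2–OC(O)CF3 group on the ring A oxygen para to the cinnamoyl group (racemic; not isolated) | CC1=C[C@H](c2c(O[Si](CC)(CC)OC(=O)C(F)(F)F)ccc(C(=O)/C=C/c3ccc(OC(C)=O)cc3OC(C)=O)c2O)[C@H](C(=O)c2ccc(O[Si](C)(C)C(C)(C)C)c(/C=C/C(C)C)c2O[Si](C)(C)C(C)(C)C)[C@@H](c2ccc(O[Si](C)(C)C(C)(C)C)cc2O[Si](C)(C)C(C)(C)C)C1 | intermediate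
26 | racemic protected cyclohexene (3S,4R,5S drawn): Artonin C with acetates on both ring B oxygens and TBS ethers on the ring C and ring D oxygens | CC1=C[C@H](c2c(O)ccc(C(=O)/C=C/c3ccc(OC(C)=O)cc3OC(C)=O)c2O)[C@H](C(=O)c2ccc(O[Si](C)(C)C(C)(C)C)c(/C=C/C(C)C)c2O[Si](C)(C)C(C)(C)C)[C@@H](c2ccc(O[Si](C)(C)C(C)(C)C)cc2O[Si](C)(C)C(C)(C)C)C1 | intermediate
27 | (3S,4R,5S)-protected cyclohexene: single enantiomer of 26 | CC1=C[C@H](c2c(O)ccc(C(=O)/C=C/c3ccc(OC(C)=O)cc3OC(C)=O)c2O)[C@H](C(=O)c2ccc(O[Si](C)(C)C(C)(C)C)c(/C=C/C(C)C)c2O[Si](C)(C)C(C)(C)C)[C@@H](c2ccc(O[Si](C)(C)C(C)(C)C)cc2O[Si](C)(C)C(C)(C)C)C1 | intermediate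
28 | Artonin C | CC1=C[C@H](c2c(O)ccc(C(=O)/C=C/c3ccc(O)cc3O)c2O)[C@H](C(=O)c2ccc(O)c(/C=C/C(C)C)c2O)[C@@H](c2ccc(O)cc2O)C1 | target

Total step count: 21. Longest linear sequence: 13 steps (steps 5 to 9, then 14 to 21).

Steps most likely to fail

Step 18. The enone may isomerise thermally from Z to E (or the aryl silyl ether may be lost) faster than the hindered (Z)-diene cyclises, which would erode the configuration at C4. The fallback gives up kinetic control at C4. Setting out from 23, the enone is deliberately isomerised with catalytic DABCO in CH2Cl2 to the (E)-enone F1. Its tethered cycloaddition in toluene at 80 °C still delivers ring A exo and should give the C4-epimeric cycloadduct F2. Protodesilylation as in step 19 passes through the C4-epimeric silyl trifluoroacetate F3 to the C4-epimeric cyclohexene F4. C4 is the only enolisable stereocentre and, with the ortho-oxygen of ring C still silylated, is equilibrated with DBU in toluene at 60 °C. No strong bias is assumed; the epimers are separated, F4 is resubmitted, and the route is rejoined at 26.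

Step 16. The hydrogenation may run on (alkane formation, reduction of the diene or the chalcone double bond), and the doubly benzylic (Z)-allylic alcohol may ionise and close a chromene ring with the free ring A hydroxyl. The fallback changes the order of events: setting out from 21, the alcohol is first oxidised with MnO2 in CH2Cl2 to the ynone F5. The semihydrogenation is then run on this electron-poor alkyne (Pd/CaCO3 poisoned with Pb(OAc)2, quinoline, toluene, −10 °C), which gives 23 directly and bypasses 22.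

Step 15. The ortho-alkynylphenol formed next to the free ring A hydroxyl may cyclise to a benzofuran under Pd/Cu catalysis, and the amine or a copper acetylide may cleave the aryl silyl ether. The fallback is a copper-free and amine-free coupling: setting out from 19, the alkyne is stannylated with Bu3SnOMe at 60 °C (methanol removed) to the alkynylstannane F6. Stille coupling of F6 with 20 (Pd2(dba)3, AsPh3, THF, 50 °C) returns to 21.

Further compounds
F1 | step 18 | (E)-enone isomer of 23 | CC(=O)Oc1ccc(/C=C/C(=O)c2ccc(O[Si](CC)(CC)/C=C(C)\C=C\c3ccc(O[Si](C)(C)C(C)(C)C)cc3O[Si](C)(C)C(C)(C)C)c(/C=C/C(=O)c3ccc(O[Si](C)(C)C(C)(C)C)c(/C=C/C(C)C)c3O[Si](C)(C)C(C)(C)C)c2O)c(OC(C)=O)c1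
F2 | step 18 | C4-epimeric cycloadduct (racemic; 2R,3S,4S,5S drawn) | CC1=C[C@H](c2ccc(O[Si](C)(C)C(C)(C)C)cc2O[Si](C)(C)C(C)(C)C)[C@H](C(=O)c2ccc(O[Si](C)(C)C(C)(C)C)c(/C=C/C(C)C)c2O[Si](C)(C)C(C)(C)C)[C@@H]2[C@H]1[Si](CC)(CC)Oc1ccc(C(=O)/C=C/c3ccc(OC(C)=O)cc3OC(C)=O)c(O)c12
F3 | step 18 | C4-epimeric silyl trifluoroacetate (racemic; not isolated) | CC1=C[C@H](c2c(O[Si](CC)(CC)OC(=O)C(F)(F)F)ccc(C(=O)/C=C/c3ccc(OC(C)=O)cc3OC(C)=O)c2O)[C@@H](C(=O)c2ccc(O[Si](C)(C)C(C)(C)C)c(/C=C/C(C)C)c2O[Si](C)(C)C(C)(C)C)[C@@H](c2ccc(O[Si](C)(C)C(C)(C)C)cc2O[Si](C)(C)C(C)(C)C)C1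
F4 | step 18 | C4-epimer of 26 (racemic; 3S,4S,5S drawn) | CC1=C[C@H](c2c(O)ccc(C(=O)/C=C/c3ccc(OC(C)=O)cc3OC(C)=O)c2O)[C@@H](C(=O)c2ccc(O[Si](C)(C)C(C)(C)C)c(/C=C/C(C)C)c2O[Si](C)(C)C(C)(C)C)[C@@H](c2ccc(O[Si](C)(C)C(C)(C)C)cc2O[Si](C)(C)C(C)(C)C)C1
F5 | step 16 | tethered ynone (carbinol of 21 oxidised to the ketone) | CC(=O)Oc1ccc(/C=C/C(=O)c2ccc(O[Si](CC)(CC)/C=C(C)\C=C\c3ccc(O[Si](C)(C)C(C)(C)C)cc3O[Si](C)(C)C(C)(C)C)c(C#CC(=O)c3ccc(O[Si](C)(C)C(C)(C)C)c(/C=C/C(C)C)c3O[Si](C)(C)C(C)(C)C)c2O)c(OC(C)=O)c1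
F6 | step 15 | 1-{2,4-bis(tert-butyldimethylsilyloxy)-3-[(E)-3-methylbut-1-en-1-yl]phenyl}-3-(tributylstannyl)prop-2-yn-1-ol | CCCC[Sn](CCCC)(CCCC)C#CC(O)c1ccc(O[Si](C)(C)C(C)(C)C)c(/C=C/C(C)C)c1O[Si](C)(C)C(C)(C)C
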